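**Retrosynthetic overview**
- Feature: number the benzofuran O1, C2 (aryl-bearing), C3 (OMe-bearing), C3a, C4–C7, C7a, and the aryl ring C1'–C6'. C3a lies ortho to O1 and para to the C6 oxygen, so it is the most nucleophilic carbon of a 4-substituted resorcinol. The C2=C3 enediol diether has the oxidation level of an arylglyoxal.
- Last disconnection: the 2'-OH is carried as a mesylate and freed with hydroxide after the ring is made.
- Key disconnection: C3–C3a, C3–OMe and O1–C2 are cut together. This opens the furan ring, the only ring formed (both benzene rings are bought), and gives 4-prenylresorcinol, 2-mesyloxy-4-methoxyphenylglyoxal and methanol.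
- Precursors: the glyoxal comes from paeonol by mesylation and Riley oxidation, and it is dried to the free dicarbonyl form and used fresh. 4-Prenylresorcinol comes from 4-bromoresorcinol (bis-THP ether, Br–Li exchange, prenyl bromide, PPTS/MeOH), which fixes the prenyl position that direct C-prenylation of resorcinol does not control.

Key step: step 6

Assumption: the target has no stereocentre, and its only alkene carries two identical methyl groups. The compound is therefore achiral, no enantiomer question arises, and the SMILES given defines the target completely.

**Step 1**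
Reactants: 1 paeonol (2-hydroxy-4-methoxyacetophenone)
Product: 2 2-acetyl-5-methoxyphenyl methanesulfonate
Conditions: MsCl (1.3 equiv), Et3N (1.8 equiv), CH2Cl2, 0 °C to rt
Reagents that add atoms: methanesulfonyl chloride, CS(=O)(=O)Cl
Why: O-sulfonylation of a phenol with a sulfonyl chloride and a tertiary amine is general and also takes the hydrogen-bonded ortho-hydroxyl of 1, and Et3N at or below rt is too weak a base to start the aldol-type closure of the mesyl CH3 onto the acetyl group that stronger bases cause.

**Step 2**
Reactants: 2 2-acetyl-5-methoxyphenyl methanesulfonate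
Product: 3 5-methoxy-2-(2-oxoacetyl)phenyl methanesulfonate (arylglyoxal, free dicarbonyl form)
Conditions: SeO2 (1.3 equiv), 1,4-dioxane/H2O 30:1, 95 °C; Celite, brine wash; PhMe azeotrope, vacuum; used fresh
Reagents that add atoms: selenium dioxide, O=[Se]=O
Why: Riley oxidation of an aryl methyl ketone stops at the arylglyoxal while the aryl mesylate and aryl methyl ether are inert to SeO2 in hot dioxane, the wash removes selenous acid that could later oxidise the prenyl group, and stripping all water as the toluene azeotrope delivers the free dicarbonyl form, which is used the same day because arylglyoxals oligomerise and draw moisture on storage.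

**Step 3**
Reactants: 4 4-bromoresorcinol
Product: 5 1-bromo-2,4-bis(tetrahydropyran-2-yloxy)benzene (diastereomer mixture at the two acetal carbons)
Conditions: 3,4-dihydro-2H-pyran (3 equiv), PPTS (5 mol %), CH2Cl2, rt
Reagents that add atoms: 3,4-dihydro-2H-pyran, C1=COCCC1
Why: Acid-catalysed addition of the phenols to the enol ether (tetrahydropyranylation) masks both acidic protons for the organolithium step as acetals that later leave under acid too weak to protonate a prenyl alkene, and the acetal stereocentres are removed again in step 5.

**Step 4**
Reactants: 5 1-bromo-2,4-bis(tetrahydropyran-2-yloxy)benzene; 6 prenyl bromide (1-bromo-3-methylbut-2-ene)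
Product: 8 1-(3-methylbut-2-enyl)-2,4-bis(tetrahydropyran-2-yloxy)benzene, via 2,4-bis(tetrahydropyran-2-yloxy)phenyllithium 7 (not isolated)
Conditions: n-BuLi (1.05 equiv), THF, −78 °C; then 6 (1.3 equiv), −78 to 0 °C
Reagents that add atoms: prenyl bromide, CC(C)=CCBr
Why: Bromine–lithium exchange places the carbanion only on the carbon that carried bromine (future C5), and SN2 alkylation of the aryllithium at the unhindered CH2 of the allylic bromide, which is far more reactive than the 1-bromobutane formed, gives the linear prenyl arene with full regiocontrol.

**Step 5**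
Reactants: 8 1-(3-methylbut-2-enyl)-2,4-bis(tetrahydropyran-2-yloxy)benzene
Product: 9 4-prenylresorcinol, 4-(3-methylbut-2-enyl)benzene-1,3-diol
Conditions: PPTS (0.2 equiv), MeOH, 40 °C; NaHCO3
Reagents that add atoms: none
Why: Transacetalisation of aryl THP ethers with methanol is fast under PPTS, and this buffered acid does not protonate the trisubstituted alkene, so closure of the o-prenylphenol to a chroman is not expected.

**Step 6**
Reactants: 3 arylglyoxal 5-methoxy-2-(2-oxoacetyl)phenyl methanesulfonate; 9 4-prenylresorcinol; 10 methanol (reactant and solvent)
Product: 14 2-[6-hydroxy-3-methoxy-5-(3-methylbut-2-enyl)-1-benzofuran-2-yl]-5-methoxyphenyl methanesulfonate, via glyoxal methyl hemiacetal 11 (not isolated), via α-methoxy ketone 12 (not isolated), via cyclic hemiketal 13 (not isolated)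
Conditions: Sc(OTf)3 (5 mol %), dry MeOH (0.05 M), N2; 3 (1.2 equiv) 30 min at rt, then 9 added slowly at 0 °C, then rt to 40 °C; NaHCO3 quench
Reagents that add atoms: methanol, CO
Why: Proposed new method: the aldehyde carbon of 3 adds solvent methanol to give the hemiacetal 11, which under Sc(III) ionises to the acyl-substituted oxocarbenium ion and is attacked by C6 of 9 (future C3a) in a Friedel–Crafts alkoxyalkylation, and any C3 carbinol formed by attack on the aldehyde form re-ionises through the quinone methide supported by the para (future C6) hydroxyl and is captured by the solvent, so that both paths lead to 12. The hydroxyl ortho to the new bond then adds to the aryl ketone (5-exo-trig closure of the furan ring, O1–C2) to give 13, and loss of water through the C2 oxocarbenium ion followed by loss of H3 aromatises the ring, which puts the methoxy group on an sp2 carbon and takes it out of the ionisation equilibria. The closest known reaction type is the Lewis- or Brønsted-acid-catalysed three-component condensation of arylglyoxals, phenols and a third nucleophile (sulfonamides, indoles, 1,3-dicarbonyls or a second phenol) to 2-aryl-3-substituted benzofurans, and the new element is methanol as the third partner, so that a C3–O bond is made. No stereocentre has to be controlled, because the centres at C2 and C3 of 12 and 13 are transient and are erased on aromatisation. Site selectivity for C6 over C2 of the resorcinol rests on ortho/para activation of C6 by both hydroxyls, on the crowding of C2 between them and on C4 being blocked by the prenyl group, while methanol should win over a second arylation at C3 through its large excess over the two equivalents of water released, the dry form of 3, the slow addition of 9 and the slight excess of 3. The mesylate keeps the 2'-oxygen from closing onto the glyoxal and raises the electrophilicity of the ketone, and a few mol % of metal triflate in methanol, where acidity is levelled to that of MeOH2+, at or below 40 °C should leave the prenyl alkene unprotonated (no chroman, no methanol adduct).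

**Step 7**
Reactants: 14 2'-O-mesyl derivative of the target
Product: 15 target
Conditions: 2 M aq NaOH (6 equiv), 1,4-dioxane, degassed, N2, 60 °C; then aq citric acid to pH 5, 0 °C
Reagents that add atoms: none
Why: Alkaline hydrolysis of an aryl methanesulfonate by S–O cleavage is a known phenol deprotection to which the aromatic enol ether, the aryl methyl ether and the prenyl group are inert, dioxane is used instead of an alcohol cosolvent so that no methyl methanesulfonate can form and methylate the phenoxides, and exclusion of air protects the electron-rich bis-phenoxide.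

**Compound list**
1 | paeonol (2-hydroxy-4-methoxyacetophenone) | CC(=O)c1ccc(OC)cc1O | starting material
2 | 2-acetyl-5-methoxyphenyl methanesulfonate | CC(=O)c1ccc(OC)cc1OS(C)(=O)=O | intermediate
3 | 5-methoxy-2-(2-oxoacetyl)phenyl methanesulfonate (arylglyoxal) | COc1ccc(C(=O)C=O)c(OS(C)(=O)=O)c1 | intermediate
4 | 4-bromoresorcinol | Oc1ccc(Br)c(O)c1 | starting material
5 | 1-bromo-2,4-bis(tetrahydropyran-2-yloxy)benzene (diastereomer mixture) | Brc1ccc(OC2CCCCO2)cc1OC1CCCCO1 | intermediate
6 | prenyl bromide | CC(C)=CCBr | starting material
7 | 2,4-bis(tetrahydropyran-2-yloxy)phenyllithium | [Li]c1ccc(OC2CCCCO2)cc1OC1CCCCO1 | intermediate (not isolated)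
8 | 1-(3-methylbut-2-enyl)-2,4-bis(tetrahydropyran-2-yloxy)benzene (diastereomer mixture) | CC(C)=CCc1ccc(OC2CCCCO2)cc1OC1CCCCO1 | intermediate
9 | 4-prenylresorcinol, 4-(3-methylbut-2-enyl)benzene-1,3-diol | CC(C)=CCc1ccc(O)cc1O | intermediate
10 | methanol | CO | starting material
11 | 2-(2-hydroxy-2-methoxyacetyl)-5-methoxyphenyl methanesulfonate (methyl hemiacetal, racemic) | COc1ccc(C(=O)C(O)OC)c(OS(C)(=O)=O)c1 | intermediate (not isolated)
12 | 2-{2-[2,4-dihydroxy-5-(3-methylbut-2-enyl)phenyl]-2-methoxyacetyl}-5-methoxyphenyl methanesulfonate (racemic) | COc1ccc(C(=O)C(OC)c2cc(CC=C(C)C)c(O)cc2O)c(OS(C)(=O)=O)c1 | intermediate (not isolated)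
13 | 2-[2,6-dihydroxy-3-methoxy-5-(3-methylbut-2-enyl)-2,3-dihydro-1-benzofuran-2-yl]-5-methoxyphenyl methanesulfonate (diastereomer mixture, racemic) | COc1ccc(C2(O)Oc3cc(O)c(CC=C(C)C)cc3C2OC)c(OS(C)(=O)=O)c1 | intermediate (not isolated)
14 | 2'-O-mesyl derivative of the target | COc1ccc(-c2oc3cc(O)c(CC=C(C)C)cc3c2OC)c(OS(C)(=O)=O)c1 | intermediate
15 | target (achiral) | COc1ccc(-c2oc3cc(O)c(CC=C(C)C)cc3c2OC)c(O)c1 | target

**Step count**
- Total step count: 7
- Longest linear sequence: 5 (steps 3, 4, 5, 6, 7 from 4-bromoresorcinol). The paeonol branch (steps 1 and 2) joins at step 6.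

**Steps most likely to fail**

1. Step 6.
   - Risk: ring closure and dehydration may outrun the exchange of hydroxyl for methoxyl at C3, so that C3 ends at the ketone level. Alternatively, a second molecule of 9 may capture the C3 cation.
   - Fallback: it uses known reaction types only, sets out from 3 and 9, comes back at 14, and separates the three bond formations.
   - Friedel–Crafts hydroxyalkylation of 9 with 3 in acetonitrile (cat. Sc(OTf)3, rt) should give the benzoin 2-{2-[2,4-dihydroxy-5-(3-methylbut-2-enyl)phenyl]-2-hydroxyacetyl}-5-methoxyphenyl methanesulfonate F1.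
   - Mild acid (PPTS, MeCN, 50 °C, N2) should close F1 by hemiketalisation and loss of water to the 2-arylbenzofuran-3(2H)-one 2-[6-hydroxy-5-(3-methylbut-2-enyl)-3-oxo-2,3-dihydro-1-benzofuran-2-yl]-5-methoxyphenyl methanesulfonate F2. F2 is kept under nitrogen because such ketones autoxidise at C2.
   - Acid-catalysed enol ether formation with trimethyl orthoformate (cat. CSA, MeOH, 40 °C) converts the ketone and leaves the phenol alone, and should give 14.

2. Step 7.
   - Risk: S–O cleavage of the hindered ortho-substituted mesylate may be slow. The prolonged heating in base would then expose the electron-rich bis-phenoxide to oxidation by traces of air.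
   - Fallback: it sets out from 1, comes back at 15, and replaces the sulfonate by a fluoride-labile group so that the last step runs near neutrality.
   - Silylation of 1 (TIPSOTf, 2,6-lutidine, CH2Cl2) gives 1-[4-methoxy-2-(triisopropylsilyloxy)phenyl]ethan-1-one F3.
   - Riley oxidation as in step 2 gives 2-[4-methoxy-2-(triisopropylsilyloxy)phenyl]-2-oxoacetaldehyde F4.
   - Condensation of F4 with 9 and 10 as in step 6 gives 3-methoxy-2-[4-methoxy-2-(triisopropylsilyloxy)phenyl]-5-(3-methylbut-2-enyl)-1-benzofuran-6-ol F5.
   - TBAF buffered with AcOH (THF, 0 °C) then frees 15.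

3. Step 4.
   - Risk: the aryllithium may be quenched by proton transfer (elimination on the allylic bromide), may exchange halogen with it and give homocoupling, or may attack at the tertiary terminus.
   - Fallback: it sets out from 6, comes back at 9, and uses no protecting groups, so it bypasses steps 3 to 5.
   - Bought resorcinol F6 is used in excess and is C-alkylated with 6 in aqueous KOH at rt. A protic medium favours C-alkylation of the phenoxide.
   - 9 is separated by chromatography from the 2-prenyl, diprenyl and O-prenyl products that this less selective reaction also forms. The excess resorcinol is washed out with water.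

**Further compounds**
F1 | step 6 | 2-{2-[2,4-dihydroxy-5-(3-methylbut-2-enyl)phenyl]-2-hydroxyacetyl}-5-methoxyphenyl methanesulfonate (racemic) | COc1ccc(C(=O)C(O)c2cc(CC=C(C)C)c(O)cc2O)c(OS(C)(=O)=O)c1
F2 | step 6 | 2-[6-hydroxy-5-(3-methylbut-2-enyl)-3-oxo-2,3-dihydro-1-benzofuran-2-yl]-5-methoxyphenyl methanesulfonate (racemic) | COc1ccc(C2Oc3cc(O)c(CC=C(C)C)cc3C2=O)c(OS(C)(=O)=O)c1
F3 | step 7 | 1-[4-methoxy-2-(triisopropylsilyloxy)phenyl]ethan-1-one | CC(=O)c1ccc(OC)cc1O[Si](C(C)C)(C(C)C)C(C)C
F4 | step 7 | 2-[4-methoxy-2-(triisopropylsilyloxy)phenyl]-2-oxoacetaldehyde | COc1ccc(C(=O)C=O)c(O[Si](C(C)C)(C(C)C)C(C)C)c1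
F5 | step 7 | 3-methoxy-2-[4-methoxy-2-(triisopropylsilyloxy)phenyl]-5-(3-methylbut-2-enyl)-1-benzofuran-6-ol | COc1ccc(-c2oc3cc(O)c(CC=C(C)C)cc3c2OC)c(O[Si](C(C)C)(C(C)C)C(C)C)c1
F6 | step 4 | resorcinol (bought, not made) | Oc1cccc(O)c1
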